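## Structural features

The target is a 3,4-dihydro-2H-cyclopenta[b]pyridine. A cyclopentadiene ring A (C4a, C5, C6, C7, C7a) is fused through C4a–C7a to a tetrahydropyridine ring B (N1, C2, C3, C4, C4a, C7a). An oxirane ring C sits on C4–C4a, so C4a is a quaternary carbon shared by all three rings. C7a=N1, C6=C7 and the exocyclic C5=C1' make a cross-conjugated 1-azatriene; C7 carries a methyl group and C5 an (E)-alkylidene (C2' cis to C6) that runs on into the chain C1'–C4'. C4 (R) and C4a (S) are adjacent and locked cis by the fusion. C2' (S, esterified by (R)-2-methylbutanoic acid, whose α-carbon is the fifth stereocentre) and C3' (S, acetate) are adjacent in the chain. The two pairs are separated by the planar C5=C1' unit and cannot easily direct each other. Fragile elements are the imine/azatriene (hydration and oligomerisation of the free base), the allylic oxirane, the allylic ester at C2', the vicinal diester (acyl migration) and the epimerisable acyl α-centre. The real difficulty is threefold: oxirane configuration against remote side-chain centres, alkene geometry, and reaching the azatriene only at the end. The key step uses the substitution pattern of ring A: methyl on C7, nitrogen on C7a, oxygen on C4a and the alkylidene on C5 are the pattern of a 4-amino-5-methyl-2-alkylidenecyclopent-4-ene-1,3-dione. Its C5–C6 bond can be made by an acyl shift in a squarate-derived alkynylcyclobutenone.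

## Logic of the disconnections

29 to 28 to 27: no skeletal bond is cut. The C7a=N1 and C6=C7 unsaturations are traced back to a C6 carbinol beside an N-Boc enamine (28) and then to the C6 ketone (27). The reason is that the azatriene must be formed last. The gain is a stable vinylogous carbamate. The forward demand is a 1,2-reduction that spares two esters and the oxirane, then loss of water and Boc under acid mild enough for the oxirane.

27 to 22 and 24: the acyl–oxygen bonds at C2' and C3' are cut. Esters would not survive the organolithium and strong-base steps, so 22 carries a triethylsilyl ether at C2' and a tert-butyldimethylsilyl ether at C3'. The demand is ordered silyl removal without acyl migration and without epimerising the α-centre of 24.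

22 to 19 and 20 (through 21): the C4–C4a and C4–O bonds of the oxirane are cut. One sulfonium ylide epoxidation then closes ring B and ring C and sets both ring stereocentres from the C4a ketone and a C4 electrophile. The gain is a monocyclic precursor with no ring stereocentre. The demand is attack at C4a and not at C6, an absolute sense imposed by 20 because the side chain is too far away, and a base that leaves C2'–H alone.

19 to 18: the C5–C6 bond is cut and C4a–C6 reconnected, so ring A contracts to a four-membered ring. The reason is that ring A and the alkene geometry then arise together by mechanism. The gain is that 18 is a simple carbonyl adduct of two fragments. The demand is migration of the acyl carbon anti to palladium, protonolysis with retention, and a nitrogen without N–H.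

18 to 7 and 17 (from 16): the C4a–C5 bond between carbinol carbon and alkyne is cut, giving a convergent union of two fragments of similar size. The demand is attack at the carbonyl next to the nitrogen-bearing carbon and a quench at low temperature.

7 to 6 to 5 to 3 and 4, and 3 to 1: the N–Boc bond, the carbon–halogen bond (iodide from chloride), the N1–C7a bond (vinylogous substitution) and the C7–CH3 bond (MeLi addition) are cut in turn. Each forward step is standard squarate chemistry; the iodide is installed here, on a robust compound, so that sulfonium formation later needs no further step.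

16 to 15 to 14 to 13, then 13 to 10 and 11, and 10 to 9 to 8: the C1'–C2' bond is cut (acylation of an acetylide). C2' is traced to a ketone reduced under catalyst control, and C3' comes unchanged from 8. The demand is a syn (3S,4S) relationship and differentiated silyl ethers.

## Other disconnections considered

Alternative 1: The cut is C4a–C5 in ring A, made on a monocyclic 4-hydroxy-2-methylcyclopent-2-enone A1 that still carries N1–C2–C3–C4 as an open arm on C4a. A1 is traced to the 2,3-dimethyl-5-substituted furan A2.
- Forward: NBS in aqueous NaHCO3 would open the furan ring of A2 oxidatively. The freed methyl ketone carbon (C5) would then add to the side-chain ketone (C4a) under the basic conditions to give A1.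
- In favour: cheap reagents and no transition metal. The C4 silyloxy centre sits next to the new C4a carbinol, so the oxirane configuration could come from substrate control (1,2-induction, then displacement at C4 by the C4a oxygen). On that point it is the better plan.
- Against: A1 has no N1–C7a bond, no alkylidene and none of C1'–C4'. Nitrogen would be joined to C7a by conjugate addition and the C7=C7a unsaturation regained by oxidation. The side chain would enter by aldol condensation at C5 with an easily epimerised α,β-dioxygenated aldehyde, and the geometry would be left to thermodynamics.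
- Comparison: both plans rest on well-understood polar steps (equal). The chosen plan fixes the C5=C1' geometry by mechanism and is convergent (better). Alternative 1 is linear and needs extra redox steps (worse on step economy). The final reduction/elimination would be shared.

Alternative 2: The cut is C7–C7a. The oxirane is present from the start in the N-Boc epoxypiperidine diazoketone A4.
- Forward: Rh2(O2CCPh3)4 would form the carbenoid at C7, which inserts into the C7a–H bond next to nitrogen (1,5-insertion) to give the cis-fused ketone A3.
- In favour: the oxirane configuration is settled early on a small robust ring, which is better than the late, reagent-controlled epoxidation chosen here. The C–H bond is activated by the carbamate nitrogen, and the bulky carboxylate ligands disfavour the 1,2-hydride shift of an α-alkyl diazoketone.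
- Against: A3 is at the wrong oxidation level. C7 and C7a become stereocentres that must later be erased, and two unsaturations, the alkylidene and the whole side chain remain to be added beside an oxirane. The carbenoid could also be intercepted by the oxirane oxygen.
- Comparison: equal in ring-forming reliability, better on oxirane control, worse on convergence, step economy and control of alkene geometry.

Alternative 3: Two cuts, C6=C7 (aldol condensation) and N1=C7a (aza-Wittig), lead to the acyclic epoxy keto enal azide A6.
- Forward: LiN(SiMe3)2 at low temperature would enolise the ethyl ketone on its only enolisable side. C7 would add to the C6 aldehyde (5-exo-trig) and water would be lost to give the cyclopentenone azide A5. A phosphine would then close ring B.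
- In favour: all stereocentres, both esters and the alkene geometry precede ring formation. C6=C7 appears at the right oxidation level, and the imine is made last under neutral conditions. Its endgame is better than the acid finish chosen here, and it has fewer steps after the key step.
- Against: the burden moves to A6, a tetrasubstituted oxirane between a ketone and an enal of defined geometry with no simple way to make its C4a–C5 bond. The base must distinguish the ketone from an acetate, an aldehyde and the C2' proton. A5 is a cross-conjugated dienone beside a spiro-oxirane.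
- Comparison: equal on convergence in principle and better in the endgame. It is worse in precursor accessibility and in the chemoselectivity of its key step, whereas the chosen key step starts from two readily made fragments.

Key step: step 12

Remark: 3-chloropropan-1-amine is used as its commercial hydrochloride 4 and set free in the flask.
Remark: the (1R,4R,5R) enantiomer of isothiocineole 20 is written on the assumption that its ylide face preference gives the (4R,4aS) oxirane; if a model run shows the opposite sense, the (1S,4S,5S) enantiomer is used with no other change.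

## Route

Step 1
Reactants: 1 diisopropyl squarate
Product: 3 3-isopropoxy-4-methylcyclobut-3-ene-1,2-dione, via lithium alkoxide adduct 2 (not isolated)
Conditions: MeLi, THF, −78 °C; (CF3CO)2O, −78 °C; H2O, 0 °C
Reagents that add atoms: methyllithium, C[Li]; water, O
Why: 1,2-addition of MeLi to one squarate carbonyl, trifluoroacetylation of the alkoxide and hydrolytic loss of isopropanol with 1,3-carbonyl transposition; this one-flask route to 3-alkoxy-4-alkylcyclobutenediones is standard squarate chemistry.

Step 2
Reactants: 3 3-isopropoxy-4-methylcyclobut-3-ene-1,2-dione; 4 3-chloropropan-1-amine hydrochloride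
Product: 5 3-[(3-chloropropyl)amino]-4-methylcyclobut-3-ene-1,2-dione
Conditions: Et3N, i-PrOH, 0 → 23 °C
Reagents that add atoms: none
Why: addition–elimination of the primary amine at the vinylogous ester carbon (vinylogous amide formation); the product nitrogen is non-nucleophilic, so the chloride is not displaced.

Step 3
Reactants: 5 3-[(3-chloropropyl)amino]-4-methylcyclobut-3-ene-1,2-dione
Product: 6 3-[(3-iodopropyl)amino]-4-methylcyclobut-3-ene-1,2-dione
Conditions: NaI, acetone, reflux
Reagents that add atoms: sodium iodide, [Na+].[I-]
Why: Finkelstein exchange driven by precipitation of NaCl; it is done on the robust N–H dione so that the later sulfonium formation needs no extra step on a sensitive intermediate.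

Step 4
Reactants: 6 3-[(3-iodopropyl)amino]-4-methylcyclobut-3-ene-1,2-dione
Product: 7 tert-butyl (3-iodopropyl)(2-methyl-3,4-dioxocyclobut-1-en-1-yl)carbamate
Conditions: Boc2O, DMAP (cat.), CH2Cl2, 23 °C
Reagents that add atoms: di-tert-butyl dicarbonate, CC(C)(C)OC(=O)OC(=O)OC(C)(C)C
Why: DMAP-catalysed N-acylation of the acidic vinylogous amide N–H; the tertiary carbamate removes the proton that would quench the acetylide and later permit aminopalladation.

Step 5
Reactants: 8 ethyl (S)-lactate
Product: 9 ethyl (S)-2-(tert-butyldimethylsilyloxy)propanoate
Conditions: TBSCl, imidazole, DMF, 23 °C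
Reagents that add atoms: tert-butyldimethylsilyl chloride, CC(C)(C)[Si](C)(C)Cl
Why: standard silylation of a secondary alcohol; the stereocentre (C3' of the target) is not touched.

Step 6
Reactants: 9 ethyl (S)-2-(tert-butyldimethylsilyloxy)propanoate
Product: 10 (S)-2-(tert-butyldimethylsilyloxy)-N-methoxy-N-methylpropanamide
Conditions: MeNHOMe·HCl, i-PrMgCl, THF, −20 → 0 °C
Reagents that add atoms: N,O-dimethylhydroxylamine hydrochloride, CNOC.Cl
Why: direct aminolysis of the ester by the magnesium amide formed in the flask (Weinreb amide formation), which proceeds without enolisation of the α-silyloxy centre.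

Step 7
Reactants: 10 (S)-2-(tert-butyldimethylsilyloxy)-N-methoxy-N-methylpropanamide; 11 ethynyltrimethylsilane
Product: 13 (S)-4-(tert-butyldimethylsilyloxy)-1-(trimethylsilyl)pent-1-yn-3-one, via lithium (trimethylsilyl)acetylide 12 (not isolated)
Conditions: n-BuLi, THF, −78 °C; then 10, −78 → 0 °C; aq. NH4Cl
Reagents that add atoms: none
Why: Weinreb ketone synthesis; the chelated tetrahedral adduct prevents double addition and forms the C1'–C2' bond.

Step 8
Reactants: 13 (S)-4-(tert-butyldimethylsilyloxy)-1-(trimethylsilyl)pent-1-yn-3-one
Product: 14 (3S,4S)-4-(tert-butyldimethylsilyloxy)-1-(trimethylsilyl)pent-1-yn-3-ol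
Conditions: RuCl[(R,R)-TsDPEN](p-cymene) (2 mol%, pre-activated with KOH), i-PrOH, 23 °C
Reagents that add atoms: none
Why: Noyori-type asymmetric transfer hydrogenation of an ynone, in which the alkyne takes the place of the aryl group; the (R,R) ligand delivers hydride to give the (3S) carbinol (C2'), and the non-chelation preference of the α-silyloxy ketone points the same way (syn).

Step 9
Reactants: 14 (3S,4S)-4-(tert-butyldimethylsilyloxy)-1-(trimethylsilyl)pent-1-yn-3-ol
Product: 15 (3S,4S)-4-(tert-butyldimethylsilyloxy)-3-(triethylsilyloxy)-1-(trimethylsilyl)pent-1-yne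
Conditions: TESCl, imidazole, CH2Cl2, 0 °C
Reagents that add atoms: chlorotriethylsilane, CC[Si](Cl)(CC)CC
Why: silylation under neutral amine conditions avoids 1,2-silyl migration; the triethylsilyl ether on C2' is the one that can later be removed in the presence of the tert-butyldimethylsilyl ether on C3'.

Step 10
Reactants: 15 (3S,4S)-4-(tert-butyldimethylsilyloxy)-3-(triethylsilyloxy)-1-(trimethylsilyl)pent-1-yne
Product: 16 (3S,4S)-4-(tert-butyldimethylsilyloxy)-3-(triethylsilyloxy)pent-1-yne
Conditions: K2CO3, MeOH, 0 → 23 °C
Reagents that add atoms: none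
Why: methanolysis of the C(sp)–SiMe3 bond is much faster than cleavage of secondary O-silyl ethers, and with both hydroxyls already capped no silyl shift is possible.

Step 11
Reactants: 16 (3S,4S)-4-(tert-butyldimethylsilyloxy)-3-(triethylsilyloxy)pent-1-yne; 7 tert-butyl (3-iodopropyl)(2-methyl-3,4-dioxocyclobut-1-en-1-yl)carbamate
Product: 18 tert-butyl (3-iodopropyl){4-hydroxy-2-methyl-3-oxo-4-[(3S,4S)-4-(tert-butyldimethylsilyloxy)-3-(triethylsilyloxy)pent-1-yn-1-yl]cyclobut-1-en-1-yl}carbamate (both carbinol epimers), via lithium acetylide 17 (not isolated)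
Conditions: n-BuLi, THF, −78 °C; then 7, −78 °C; aq. NH4Cl at −78 °C
Reagents that add atoms: none
Why: 1,2-addition of a lithium acetylide to a cyclobutenedione; the carbonyl conjugated with nitrogen through the ring alkene (vinylogous carbamate) is the less electrophilic, so attack should occur at the carbonyl beside the nitrogen-bearing carbon, which becomes C4a. The cold quench forestalls alkoxide-triggered ring opening and N-to-O Boc transfer; the carbinol configuration is irrelevant because step 12 erases it.

Step 12
Reactants: 18 tert-butyl (3-iodopropyl){4-hydroxy-2-methyl-3-oxo-4-[(3S,4S)-4-(tert-butyldimethylsilyloxy)-3-(triethylsilyloxy)pent-1-yn-1-yl]cyclobut-1-en-1-yl}carbamate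
Product: 19 N-Boc N-(3-iodopropyl) 4-amino-5-methyl-2-[(E)-(2S,3S)-3-(tert-butyldimethylsilyloxy)-2-(triethylsilyloxy)butylidene]cyclopent-4-ene-1,3-dione (C2' cis to C6)
Conditions: Pd(OCOCF3)2 (10 mol%), THF, 23 °C
Reagents that add atoms: none
Why: Pd(OCOCF3)2 (electrophilic divalent palladium) coordinates the C5≡C1' alkyne of 18, and the C4a–C6 bond, pushed by the C4a hydroxyl, migrates to C5 on the face opposite the metal, so that C4a becomes a ketone and a vinylpalladium species carries palladium on C1' trans to C6. Protonolysis of the C1'–Pd bond by the proton released from the hydroxyl occurs with retention and returns the catalyst. The closest known reaction type is the palladium-catalysed ring enlargement of 4-alkynyl-4-hydroxycyclobutenones to 2-alkylidenecyclopent-4-ene-1,3-diones, applied here to a member with a carbamate nitrogen on the ring alkene. Ring A is closed by the 1,2-acyl shift itself, a ring enlargement driven by release of four-ring strain and not an end-on cyclisation, so no exo or endo mode applies. No stereocentre is created and the carbinol centre is erased, so both epimers of 18 converge. Two selectivities are needed: migration of the acyl carbon C6 and not the alkenyl carbon C7a, which this substrate class shows even when the alkenyl carbon bears a donor, and the (E) geometry, which follows from anti migration plus retentive protonolysis and places C2' cis to C6. The fully substituted nitrogen leaves no N–H for aminopalladation, and silyl ethers at C2' and C3' avoid the acyloxy shifts a propargylic ester would invite.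

Step 13
Reactants: 19 N-Boc N-(3-iodopropyl) 4-amino-5-methyl-2-alkylidenecyclopent-4-ene-1,3-dione; 20 (1R,4R,5R)-isothiocineole
Product: 22 N-Boc (4R,4aS)-4,4a-epoxy-7-methyl-6-oxo-5-[(2S,3S)-3-(tert-butyldimethylsilyloxy)-2-(triethylsilyloxy)butylidene]-2,3,4,4a,5,6-hexahydro-1H-cyclopenta[b]pyridine (C2' cis to C6), via sulfonium tetrafluoroborate 21 (not isolated)
Conditions: 20 (2 equiv), AgBF4, CH2Cl2, 23 °C, dark; then LiN(SiMe3)2, THF, −78 °C
Reagents that add atoms: none
Why: AgBF4 removes iodide so that the sulfide is alkylated at C4; the base then takes the only accessible α-proton of the sulfonium salt (C4–H), and the ylide adds to the neighbouring C4a ketone (6-exo-trig) before the alkoxide displaces the sulfide with inversion at C4 (3-exo-tet), an intramolecular Corey–Chaykovsky epoxidation. The tether enforces cis fusion of oxirane and ring B, so C4 and C4a are set together; their absolute sense is governed by the bicyclic sulfonium group, which shields one face of the ylide carbon. C6 is spared because it is the vinylogous carbamate carbonyl and could be reached only through a strained seven-membered closure.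

Step 14
Reactants: 22 N-Boc epoxy enone with C2'-OTES and C3'-OTBS
Product: 23 the C2' alcohol of 22 (C3'-OTBS retained)
Conditions: HF·pyridine, pyridine, THF, 0 °C
Reagents that add atoms: none
Why: buffered fluoride cleaves a secondary triethylsilyl ether far faster than a secondary tert-butyldimethylsilyl ether, and the buffered medium spares the oxirane and the Boc group.

Step 15
Reactants: 23 C2' alcohol; 24 (R)-2-methylbutanoic acid
Product: 25 the C2' (R)-2-methylbutanoate of 23 (C3'-OTBS retained)
Conditions: DCC, DMAP (cat.), CH2Cl2, 0 → 23 °C
Reagents that add atoms: none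
Why: Steglich esterification of a secondary allylic alcohol; carbodiimide activation at low temperature avoids the ketene pathway that would epimerise the acyl α-centre.

Step 16
Reactants: 25 C2' ester with C3'-OTBS
Product: 26 the C3' alcohol of 25
Conditions: HF·pyridine, pyridine, THF, 23 °C
Reagents that add atoms: none
Why: acidic fluoride removes the remaining silyl ether; the absence of alkoxide suppresses 1,2-acyl migration from C2' to C3'.

Step 17
Reactants: 26 C3' alcohol
Product: 27 N-Boc (4R,4aS)-4,4a-epoxy-7-methyl-6-oxo-5-[(2S,3S)-3-acetoxy-2-{[(R)-2-methylbutanoyl]oxy}butylidene]-2,3,4,4a,5,6-hexahydro-1H-cyclopenta[b]pyridine (C2' cis to C6)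
Conditions: Ac2O, pyridine, DMAP (cat.), CH2Cl2, 0 °C
Reagents that add atoms: acetic anhydride, CC(=O)OC(C)=O
Why: standard acetylation, fast enough at 0 °C to outrun acyl migration.

Step 18
Reactants: 27 N-Boc epoxy enone diester
Product: 28 the C6 alcohol of 27 (both C6 epimers; used without chromatography)
Conditions: NaBH4, CeCl3·7H2O, MeOH, −78 °C
Reagents that add atoms: none
Why: Luche reduction; CeCl3 directs NaBH4 to 1,2-addition at the cross-conjugated C6 ketone at a temperature where the esters and the oxirane are inert. The new C6 centre is left uncontrolled because step 19 removes it.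

Step 19
Reactants: 28 C6 alcohol
Product: 29 the target, (4R,4aS)-4,4a-epoxy-7-methyl-5-[(E)-(2S,3S)-3-acetoxy-2-{[(R)-2-methylbutanoyl]oxy}butylidene]-3,4,4a,5-tetrahydro-2H-cyclopenta[b]pyridine
Conditions: CF3CO2H, CH2Cl2, 0 °C; cold aq. NaHCO3
Reagents that add atoms: none
Why: acid ionises the doubly allylic C6 carbinol to a cation stabilised through C7=C7a by the carbamate nitrogen (an N-acyliminium ion), which sheds the tert-butyl group as 2-methylpropene and then CO2, leaving the C7a=N1 imine conjugated with C6=C7. Both C6 epimers converge, and the protonated azatriene is the stable form until the cold neutralisation.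

## Compound list

1 | diisopropyl squarate (3,4-diisopropoxycyclobut-3-ene-1,2-dione) | CC(C)OC1=C(OC(C)C)C(=O)C1=O | starting material
2 | lithium 2,3-diisopropoxy-1-methyl-4-oxocyclobut-2-en-1-olate (formed in the flask) | CC(C)OC1=C(OC(C)C)C(C)([O-])C1=O.[Li+] | intermediate
3 | 3-isopropoxy-4-methylcyclobut-3-ene-1,2-dione | CC1=C(OC(C)C)C(=O)C1=O | intermediate
4 | 3-chloropropan-1-amine hydrochloride | Cl.NCCCCl | starting material
5 | 3-[(3-chloropropyl)amino]-4-methylcyclobut-3-ene-1,2-dione | CC1=C(NCCCCl)C(=O)C1=O | intermediate
6 | 3-[(3-iodopropyl)amino]-4-methylcyclobut-3-ene-1,2-dione | CC1=C(NCCCI)C(=O)C1=O | intermediate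
7 | tert-butyl (3-iodopropyl)(2-methyl-3,4-dioxocyclobut-1-en-1-yl)carbamate | CC1=C(N(CCCI)C(=O)OC(C)(C)C)C(=O)C1=O | intermediate
8 | ethyl (S)-lactate | CCOC(=O)[C@H](C)O | starting material
9 | ethyl (S)-2-(tert-butyldimethylsilyloxy)propanoate | CCOC(=O)[C@H](C)O[Si](C)(C)C(C)(C)C | intermediate
10 | (S)-2-(tert-butyldimethylsilyloxy)-N-methoxy-N-methylpropanamide | CON(C)C(=O)[C@H](C)O[Si](C)(C)C(C)(C)C | intermediate
11 | ethynyltrimethylsilane | C#C[Si](C)(C)C | starting material
12 | lithium (trimethylsilyl)acetylide (formed in the flask) | [Li]C#C[Si](C)(C)C | intermediate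
13 | (S)-4-(tert-butyldimethylsilyloxy)-1-(trimethylsilyl)pent-1-yn-3-one | C[Si](C)(C)C#CC(=O)[C@H](C)O[Si](C)(C)C(C)(C)C | intermediate
14 | (3S,4S)-4-(tert-butyldimethylsilyloxy)-1-(trimethylsilyl)pent-1-yn-3-ol | C[Si](C)(C)C#C[C@H](O)[C@H](C)O[Si](C)(C)C(C)(C)C | intermediate
15 | (3S,4S)-4-(tert-butyldimethylsilyloxy)-3-(triethylsilyloxy)-1-(trimethylsilyl)pent-1-yne | C[Si](C)(C)C#C[C@H](O[Si](CC)(CC)CC)[C@H](C)O[Si](C)(C)C(C)(C)C | intermediate
16 | (3S,4S)-4-(tert-butyldimethylsilyloxy)-3-(triethylsilyloxy)pent-1-yne | C#C[C@H](O[Si](CC)(CC)CC)[C@H](C)O[Si](C)(C)C(C)(C)C | intermediate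
17 | lithium acetylide of 16 (formed in the flask) | [Li]C#C[C@H](O[Si](CC)(CC)CC)[C@H](C)O[Si](C)(C)C(C)(C)C | intermediate
18 | N-Boc N-(3-iodopropyl) 3-amino-4-hydroxy-2-methyl-4-[(3S,4S)-4-(tert-butyldimethylsilyloxy)-3-(triethylsilyloxy)pent-1-ynyl]cyclobut-2-enone, carbinol epimers | CC1=C(N(CCCI)C(=O)OC(C)(C)C)C(O)(C#C[C@H](O[Si](CC)(CC)CC)[C@H](C)O[Si](C)(C)C(C)(C)C)C1=O | intermediate
19 | N-Boc N-(3-iodopropyl) 4-amino-5-methyl-2-[(E)-(2S,3S)-3-(tert-butyldimethylsilyloxy)-2-(triethylsilyloxy)butylidene]cyclopent-4-ene-1,3-dione | CC1=C(N(CCCI)C(=O)OC(C)(C)C)C(=O)/C(=C/[C@H](O[Si](CC)(CC)CC)[C@H](C)O[Si](C)(C)C(C)(C)C)C1=O | intermediate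
20 | (1R,4R,5R)-isothiocineole (4,7,7-trimethyl-6-thiabicyclo[3.2.1]octane) | C[C@@H]1CC[C@@H]2C[C@H]1SC2(C)C | starting material
21 | S-alkyl isothiocineolium tetrafluoroborate of 19 (sulfur bonded to C4, alkyl group syn to the one-carbon bridge; formed in the flask) | C[C@@H]1CC[C@@H]2C[C@H]1[S@@+](CCCN(C(=O)OC(C)(C)C)C3=C(C)C(=O)\C(=C/[C@H](O[Si](CC)(CC)CC)[C@H](C)O[Si](C)(C)C(C)(C)C)C3=O)C2(C)C.F[B-](F)(F)F | intermediate
22 | N-Boc (4R,4aS)-4,4a-epoxy-6-oxo enone with C2'-OTES and C3'-OTBS, C2' cis to C6 | CC[Si](CC)(CC)O[C@@H](/C=C1\C(=O)C(C)=C2N(C(=O)OC(C)(C)C)CC[C@H]3O[C@]213)[C@H](C)O[Si](C)(C)C(C)(C)C | intermediate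
23 | C2' alcohol of 22 | O[C@@H](/C=C1\C(=O)C(C)=C2N(C(=O)OC(C)(C)C)CC[C@H]3O[C@]213)[C@H](C)O[Si](C)(C)C(C)(C)C | intermediate
24 | (R)-2-methylbutanoic acid | CC[C@@H](C)C(=O)O | starting material
25 | C2' (R)-2-methylbutanoate with C3'-OTBS | CC[C@@H](C)C(=O)O[C@@H](/C=C1\C(=O)C(C)=C2N(C(=O)OC(C)(C)C)CC[C@H]3O[C@]213)[C@H](C)O[Si](C)(C)C(C)(C)C | intermediate
26 | C2' (R)-2-methylbutanoate with free C3' hydroxyl | CC[C@@H](C)C(=O)O[C@@H](/C=C1\C(=O)C(C)=C2N(C(=O)OC(C)(C)C)CC[C@H]3O[C@]213)[C@H](C)O | intermediate
27 | N-Boc epoxy enone with C2' (R)-2-methylbutanoate and C3' acetate | CC[C@@H](C)C(=O)O[C@@H](/C=C1\C(=O)C(C)=C2N(C(=O)OC(C)(C)C)CC[C@H]3O[C@]213)[C@H](C)OC(C)=O | intermediate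
28 | C6 alcohol of 27 (C6 epimers) | CC[C@@H](C)C(=O)O[C@@H](/C=C1\C(O)C(C)=C2N(C(=O)OC(C)(C)C)CC[C@H]3O[C@]213)[C@H](C)OC(C)=O | intermediate
29 | target CNP0149008.3 | CC[C@@H](C)C(=O)O[C@@H](/C=C1\C=C(C)C2=NCC[C@H]3O[C@]213)[C@H](C)OC(C)=O | target

## Step count and least certain steps

Total: 19 steps. Longest linear sequence: 15 steps (steps 5 to 10, then 11 to 19); the squarate arm (steps 1 to 4) joins at step 11.

Step 12 (key step). The likely failure is a diverted pathway at the palladium-activated alkyne: attack by the carbamate carbonyl in place of the acyl shift, slow protonolysis with catalyst deactivation by traces of iodide, or erosion of the alkene geometry by reversible addition to the product. Fallback: from 18, a stoichiometric iodonium source (N-iodosuccinimide, CH2Cl2, 0 °C) triggers the same anti acyl shift and gives the iodoalkylidene dione F1. Hydrodeiodination with retention, using Pd(PPh3)4 (zerovalent palladium) and Bu3SnH at 0 °C in the dark, then returns to 19; the vinyl iodide should react far faster than the primary alkyl iodide.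

Step 13. Three processes can fail:
- S-alkylation of a hindered sulfide may be slow, giving time for participation of the carbamate carbonyl at C4 or for sulfide addition to the alkylidene dione.
- The base may deprotonate C2' (epimerisation or deconjugation) or cause elimination from the sulfonium salt.
- Facial selectivity of the ylide may be poor or of the wrong sense.

Fallback: from 19, Ph2S and AgBF4 give the diphenylsulfonium salt F2. It has a single α-site, is more acidic and needs only KOt-Bu at −78 °C. Ring closure without reagent control gives 22 together with its (4S,4aR) diastereomer F3, and 22 is separated by chromatography.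

Step 11. The likely failures are addition at the carbonyl next to the methyl-bearing carbon, transfer of Boc from nitrogen to the new alkoxide, and alkoxide-accelerated ring opening on warming. Fallback: the acetylide 17 is added to 3, where attack beside the alkoxy-bearing carbon is the established regiochemistry, giving the isopropoxy carbinol F4. Exchange with 4 and Et3N gives the chloropropylamino carbinol F5, NaI in acetone gives the iodide F6, and Boc2O with DMAP returns to 18.

Step 19. The likely failure is acid-promoted opening of the oxirane or oligomerisation of the azatriene before neutralisation. Fallback: from 27, the activated (vinylogous imide) Boc group is removed without protic acid (Mg(ClO4)2, MeCN, 50 °C) to give the N–H vinylogous amide F7. Chemoselective hydrosilylation of its C6 carbonyl with IrCl(CO)(PPh3)2 and (Me2SiH)2O leaves the esters untouched and gives the silyl ether F8, which loses the silanol on neutral work-up to reach 29.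

## Further compounds

F1 | step 12 | N-Boc N-(3-iodopropyl) 4-amino-5-methyl-2-[1-iodo-(2R,3S)-3-(tert-butyldimethylsilyloxy)-2-(triethylsilyloxy)butylidene]cyclopent-4-ene-1,3-dione, iodine trans to C6 | CC1=C(N(CCCI)C(=O)OC(C)(C)C)C(=O)/C(=C(\I)[C@H](O[Si](CC)(CC)CC)[C@H](C)O[Si](C)(C)C(C)(C)C)C1=O
F2 | step 13 | diphenylsulfonium tetrafluoroborate of 19 (sulfur on C4) | CC1=C(N(CCC[S+](c2ccccc2)c2ccccc2)C(=O)OC(C)(C)C)C(=O)/C(=C/[C@H](O[Si](CC)(CC)CC)[C@H](C)O[Si](C)(C)C(C)(C)C)C1=O.F[B-](F)(F)F
F3 | step 13 | (4S,4aR) diastereomer of 22 | CC[Si](CC)(CC)O[C@@H](/C=C1\C(=O)C(C)=C2N(C(=O)OC(C)(C)C)CC[C@@H]3O[C@@]213)[C@H](C)O[Si](C)(C)C(C)(C)C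
F4 | step 11 | 4-hydroxy-3-isopropoxy-2-methyl-4-[(3S,4S)-4-(tert-butyldimethylsilyloxy)-3-(triethylsilyloxy)pent-1-ynyl]cyclobut-2-enone, carbinol epimers | CC1=C(OC(C)C)C(O)(C#C[C@H](O[Si](CC)(CC)CC)[C@H](C)O[Si](C)(C)C(C)(C)C)C1=O
F5 | step 11 | 3-[(3-chloropropyl)amino] analogue of F4 | CC1=C(NCCCCl)C(O)(C#C[C@H](O[Si](CC)(CC)CC)[C@H](C)O[Si](C)(C)C(C)(C)C)C1=O
F6 | step 11 | 3-[(3-iodopropyl)amino] analogue of F4 | CC1=C(NCCCI)C(O)(C#C[C@H](O[Si](CC)(CC)CC)[C@H](C)O[Si](C)(C)C(C)(C)C)C1=O
F7 | step 19 | N–H vinylogous amide from 27 (Boc removed) | CC[C@@H](C)C(=O)O[C@@H](/C=C1\C(=O)C(C)=C2NCC[C@H]3O[C@]213)[C@H](C)OC(C)=O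
F8 | step 19 | C6 O-(1,1,3,3-tetramethyldisiloxanyl) ether from F7 (C6 epimers) | CC[C@@H](C)C(=O)O[C@@H](/C=C1\C(O[Si](C)(C)O[SiH](C)C)C(C)=C2NCC[C@H]3O[C@]213)[C@H](C)OC(C)=O
A1 | alternative 1 | 4-hydroxy-2-methylcyclopent-2-enone bearing on C4 a 1-(tert-butyldimethylsilyloxy)-3-(Boc-amino)propyl arm, configuration as in the SMILES | O=C1C[C@@](O)([C@@H](O[Si](C)(C)C(C)(C)C)CCNC(=O)OC(C)(C)C)C=C1C
A2 | alternative 1 | 2,3-dimethyl-5-[1-(tert-butyldimethylsilyloxy)-3-(Boc-amino)propyl]furan | Cc1oc(cc1C)[C@@H](O[Si](C)(C)C(C)(C)C)CCNC(=O)OC(C)(C)C
A3 | alternative 2 | cis-fused N-Boc 4,4a-epoxy-7-methyl-octahydrocyclopenta[b]pyridin-6-one | C[C@@H]1C(=O)C[C@]23[C@H]1N(C(=O)OC(C)(C)C)CC[C@H]2O3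
A4 | alternative 2 | N-Boc 3,4-epoxy-3-(3-diazo-2-oxobutyl)piperidine | CC(=[N+]=[N-])C(=O)C[C@]12CN(C(=O)OC(C)(C)C)CC[C@H]1O2
A5 | alternative 3 | spiro-epoxy 4-alkylidene-2-methylcyclopent-2-enone azide carrying both esters | CC[C@@H](C)C(=O)O[C@@H](/C=C1\C=C(C)C(=O)[C@@]12O[C@@H]2CCN=[N+]=[N-])[C@H](C)OC(C)=O
A6 | alternative 3 | acyclic epoxy ethyl ketone enal azide carrying both esters | CC[C@@H](C)C(=O)O[C@@H](/C=C(\C=O)[C@]1(O[C@@H]1CCN=[N+]=[N-])C(=O)CC)[C@H](C)OC(C)=O
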